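(The numbers in the tables were computed with made-up constants; noise was put on by code.)

Count each amount as a fraction of its own charge: product and solid substrate against the solid charged, partner and protic impurity against what went in of each. None of the solid is in solution at the start.

| setting | winter | noon | gamma | eta | beta |
|---|---|---|---|---|---|
| solid substrate | 0.18 M | 0.18 M | 0.18 M | 0.18 M | 0.18 M |
| partner | 0.80 equiv | 0.80 equiv | 0.800 equiv | 0.800 equiv | 0.800 equiv |
| protic impurity | 5 mM | 7.9 mM | 3.60 mM | 3.60 mM | 3.60 mM |
| temperature | 55 °C | 80 °C | 100 °C | 60 °C | 80 °C |
| remark | run made earlier | run made earlier |  |  |  |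
| time |  |  | 2.5 d | 2.5 d | 2.5 d |

- winter (time / d: product / %): 4.00: 0; 8.00: 4; 12.0: 3; 15.0: 2; 20.0: 7; 25.0: 8; 30.0: 10
- noon (time / d: product / %): 0.417: 0; 1.25: 6; 2.50: 8; 3.00: 10; 5.00: 12; 6.00: 16; 8.00: 20

(readings scatter by 1.5 percentage points)

- given per volume of solution although it is solid: solid substrate
- the numbers in the tables scatter by 1.5 percentage points (one standard deviation)
- what may be going on: starting material <-> dormant form; starting material <-> intermediate + leaving ligand; partner + intermediate -> product; partner + protic impurity -> quenched reagent; solid substrate <-> starting material
- at the start none of the solid substrate is in solution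
- what has only dissolved of solid substrate counts as not reacted

* the flask with the highest amount of product, in percent of the solid substrate charged ("all alike" if they lie within 1.5 percentage points) (gamma / eta / beta / all alike)
* final product, as a percentage of the solid substrate charged, in gamma
* final product, as a percentage of the solid substrate charged, in eta
* final product, as a percentage of the solid substrate charged, in beta

Look first at beta, which has the temperature of the noon run and about half its protic impurity, and yet expect from that change no real shift from the noon reading of 8% at 2.50 d. Reckon the correction alone: beta's impurity can take 2.50% of its partner and the noon run's 5.49%. Call this fraction of the partner charge, one partner quenched per impurity, the impurity toll. Even with product rate proportional to partner, beta's lower toll adds 0.24 percentage points, less than the scatter of 1.5 points, so my figure for beta stays at the noon reading, above the forecast's, though by less than the scatter.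

The forecast gives 22% for gamma, 1.3% for eta and 7% for beta, with gamma highest: “The hottest flask wins”.

The flasks give 20.9% in gamma, 1.76% in eta and 8.97% in beta, so the forecast holds within its tolerance and product follows temperature.

    starting material ⇌ dormant form (K = 5.40, k = 6.30 × 10⁻⁶ s⁻¹, Ea = 125 kJ mol⁻¹, ΔH = −9.00 kJ mol⁻¹)
    starting material ⇌ intermediate + leaving ligand (K = 9.60 × 10⁻⁶ M, k = 2.90 × 10⁻⁵ s⁻¹, Ea = 116 kJ mol⁻¹, ΔH = 11.0 kJ mol⁻¹)
    partner + intermediate → product (k = 0.0840 M⁻¹ s⁻¹, Ea = 74.0 kJ mol⁻¹)
    partner + protic impurity → quenched reagent (k = 0.00390 M⁻¹ s⁻¹, Ea = 89.0 kJ mol⁻¹)
    solid substrate ⇌ starting material, rate k5*(cs5 - [starting material]) while solid is left; crystals form when [starting material] > cs5 (solubility = 0.0590 M, k = 3.60 × 10⁻⁵ s⁻¹)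
    (constants at 100 °C)

In beta the intermediate's half-life against partner is 0.064 h at 0.346 d, far shorter than the run's 2.5 d, and at the end it stands at 0.0111% of the charge, with made over used at 0.999, a quasi-steady state. Watch the partner instead: with protic impurity at 0% at 2.50 d, toll and product leave beta 86.3% of its partner, and the flask holds 86%; beta's neighbour flask, the same but with 0.31 M of solid substrate, has a toll of 1.45% and product 6.31%, which leaves 90.7%, and that neighbour holds 91%.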